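**Numbering.** Compounds 1–25 are fixed by the steps below and used throughout. Ring B is the benzene ring of the chromene (O1, C2–C8a). Ring A carries primed locants: C1′ ring ketone, C2′ isobutyryl carbon, C3′ enol carbon, C4′ quaternary carbon, C5′ enol carbon, C6′ bridge carbon.

## Analysis of the target

Target 25 is made of two six-membered carbocycles joined by one methylene carbon. Ring A is a cyclohexa-2,5-dienone, the enol form of a 2-acylcyclohexane-1,3,5-trione; ring B is the benzene ring of a 2,2-dimethyl-2H-chromene. The only stereocentre is the quaternary carbon C4′ (methyl and prenyl), R in the tautomer drawn. It is stereogenic only because the two flanks of ring A differ (isobutyryl on C2′, bridge on C6′), so there is no second centre to relate it to or to control it from. Ring B is fully substituted: O1 on C8a, the pyran carbon on C4a, hydroxyls on C5 and C7, isobutyryl on C6, the bridge on C8. Sensitive groups are the C3=C4 bond of the chromene (protonation, HX addition), the prenyl double bond (acid-induced cyclisation onto the neighbouring enol), the two enolised tricarbonyl units (strong vinylogous acids, O- versus C-alkylation) and the methylene bridge (retro-Michael cleavage and scrambling). The synthesis is hard for three reasons: six different substituents must be placed in order on ring B, a quaternary centre must be set whose chirality depends on remote substitution, and two different acylphloroglucinol units must be joined through CH2 without homodimers. The strategy rests on the three oxygens of ring B (O1, C5–O, C7–O): when the benzene ring and the pyran are assembled together from a four-membered ketone and an ynol ether, each oxygen comes from a different building block and can be addressed on its own.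

## Retrosynthetic reasoning

**Bridge, C6′–CH2.** Cutting the bond between the bridge carbon and C6′ divides 25 into the vinylogous acid 23, which holds the stereocentre, and the aminomethyl chromene 24. Both are stable monomers of similar size, and the quaternary centre is not touched in the union. Forward, 24 acts as a latent ortho-quinone methide (electrophile only) and 23 as a carbon nucleophile, so that homodimers are excluded by polarity.

**Bridge, C8–CH2.** Removing the aminomethyl group from 24 gives the dihydroxy ketone 20. C8 is its only free ring position, so the forward aminomethylation has no regiochemical choice.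

**C6–acyl bond and the oxygens of ring B.** The isobutyryl group of 20 is traced back through the ethyl ether 19 to the C5 ester 18, and from there to the silyl ether 16. Direct acylation could not tell C6 from C8; an acyl shift from the C5 oxygen can, because C6 is the only free position ortho to it. This needs the C5 oxygen to be the only one that can be unmasked alone, which is the case in 16 (silyl ether at C5, ethyl ether at C7, O1 in the pyran). The ethyl ether is cleaved last, with the help of the new neighbouring carbonyl.

**Ring B and pyran (key disconnection).** In 16 the bonds C4a–C8a, C5–C6, C8–C8a and O1–C2 are cut. This leaves the cyclobutenone 4, which supplies C8a with O1, C6, C7 with its ethoxy group, and C8. It also leaves the ynol ether 9, which supplies C5 with its silyloxy group, C4a, C4, C3, C2 and both methyls. Two rings and four skeletal bonds are gained, and no aromatic substitution is needed to set the oxygen pattern. Forward, the step has to open 4 to a vinylketene, add it to the alkyne with the right orientation, close the benzene ring, and then close the pyran by hydrogen shift and oxa-electrocyclisation.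

**Ynol ether 9.** The oxygen-bearing alkyne carbon is removed to give the (Z)-dienoate 6, since an ester is the most direct precursor of an ynolate. The (Z) double bond of 6 is then cut to methacrolein 5. The geometry must be set at this point and kept.

**Cyclobutenone 4.** The four-membered ring is cut into ethoxyacetylene 2 and ketene 3, which is generated from acetone 1. The polarity of 2 fixes the ethoxy group at C3.

**Ring A acid 23.** The C4′–prenyl bond is cut, which leads to the aromatic ketone 22; its acyl bond is cut in turn to give the triol 21. Forward, the alkylation has to dearomatise the ring at the methyl-bearing carbon and choose one of its two faces.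

## Alternatives that were turned down

**Alternative 1:** Ring A is cut between C2′ and C3′, leading back to the lactone A1, (3R)-3-methyl-3-(3-methylbut-2-en-1-yl)-6-(3-methyl-2-oxobutyl)pyran-2,4-dione, in which the quaternary centre already sits between a lactone carbonyl and a ketone.
- Key step: Mg(OMe)2 opens the lactone to a methyl ester, holds the triketone chain as a chelate, and the carbon between the two side-chain ketones closes onto the ester to give A2, which is the same compound as 23.
- For: the two flanks of the quaternary carbon are different functional groups from the outset, so the placing of the acyl group, which alone makes the centre stereogenic, is a matter of constitution. There is no competition between ring carbons as in step 9. On control of the stereocentre this alternative is stronger than the chosen route.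
- Against: it solves ring A only. Enantiopure A1 needs several steps including an asymmetric alkylation. The opened ester can relactonise or suffer retro-Claisen cleavage at the quaternary β-keto ester. Ring B and its three oxygens remain to be made by other means.
- Comparison: the chosen route spends two steps on ring A and puts its key step on the hexasubstituted ring B, where the constitutional problem is hardest. It offers brevity and convergence in place of a constitutionally secured stereocentre. Because A2 equals 23, this chemistry could be grafted onto the chosen route if needed.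

**Alternative 2:** Ring A of 25 is cut between C5′ and C6′ with the bridge and a protected ring B already in the chain, which gives the open-chain ester A3 (a methyl ester on the quaternary carbon and a 3-arylpropanoyl end).
- Key step: excess LiN(iPr)2 deprotonates the methylene beside the chain ketone, and this carbanion attacks the ester to give A4, the bis(methoxymethyl) ether of 25; acid then removes the acetals.
- For: the bridge carbon is part of a propanoyl chain, so the unsymmetrical methylene coupling and its scrambling risk (steps 10 and 11) are avoided. On that point it is stronger.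
- Against: the sequence is linear and carries the most advanced ring B intermediate through the chain building. A3 has several kinds of acidic C–H and a quaternary β-keto ester open to retro-Claisen cleavage. The final acetal removal needs acid in the presence of the chromene double bond and of a prenyl group next to an enol. Ring B itself is not addressed.
- Comparison: the chosen route is convergent and forms its last bond near neutrality with all five hydroxyls free.

**Alternative 3:** The pyran is cut at C8a–O1, C4a–C4 and O1–C2, leading to the silyl aryl triflate A5 and the enal A6 (3-methylbut-2-enal).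
- Key step: CsF releases the 3,5-dialkoxyaryne from A5; the carbonyl oxygen of A6 adds to the aryne carbon remote from the flanking alkoxy group and the carbonyl carbon to the other. The benzoxete opens to an ortho-quinone methide, which closes by oxa-6π to the chromene A7.
- For: every elementary step has precedent, the orientation follows from the distortion of the alkoxyaryne, and the fluoride conditions are milder than the heating of step 4. On precedent and mildness it is stronger.
- Against: it forms only the pyran. The benzene ring arrives ready-made with two oxygens under the same protecting group, so C6 and C8 must be told apart afterwards. A5 takes several steps from a symmetrical triphenol, and the acetals must later be removed by acid beside the chromene.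
- Comparison: the chosen key step forms both rings and four bonds at once, and the C5 oxygen is born as the only silyl ether, which directs the acyl group to C6. Step counts to 20 are similar, so the case for the chosen route rests on this built-in differentiation, not on length.

Key step: step 4

**Assumption:** in step 9 the catalyst pseudoenantiomer (cinchonidinium or cinchoninium salt) is chosen to deliver the (R) acid 23. The sense of induction cannot be derived beforehand; the first run shows which of the two salts is needed.

**Remark:** 23–25 are written as the enol tautomers of the target SMILES, and the descriptor R refers to these.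

## Route

**Step 1**
Reactants: 1 acetone; 2 ethoxyacetylene
Product: 4 3-ethoxycyclobut-2-en-1-one, via ketene 3 (not isolated)
Conditions: 1 cracked in a ketene generator (glowing Ni–Cr filament); gas stream into 2, CH2Cl2, −20 °C → rt
Reagents that add atoms: none
Why: [2+2] cycloaddition of ketene with an electron-rich alkyne; the CH carbon of 2 is the nucleophile and attacks the ketene carbonyl carbon, which places the ethoxy group at C3.

**Step 2**
Reactants: 5 methacrolein
Product: 6 methyl (2Z)-4-methylpenta-2,4-dienoate
Conditions: methyl bis(2,2,2-trifluoroethyl)phosphonoacetate, KN(SiMe3)2, 18-crown-6, THF, −78 °C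
Reagents that add atoms: methyl bis(2,2,2-trifluoroethyl)phosphonoacetate, COC(=O)CP(=O)(OCC(F)(F)F)OCC(F)(F)F
Why: Still–Gennari olefination; the electron-poor phosphonate with a dissociated potassium ion eliminates fast and irreversibly from the syn adduct and should give the (Z)-enoate, the enal reacting at its carbonyl group.

**Step 3**
Reactants: 6 methyl (2Z)-4-methylpenta-2,4-dienoate
Product: 9 triisopropyl{[(3Z)-5-methylhexa-3,5-dien-1-yn-1-yl]oxy}silane, via lithium (3Z)-1,1-dibromo-5-methylhexa-1,3,5-trien-2-olate 7 (not isolated), via lithium (3Z)-5-methylhexa-3,5-dien-1-yn-1-olate 8 (not isolated)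
Conditions: CH2Br2, lithium 2,2,6,6-tetramethylpiperidide, THF, −78 °C; n-BuLi, −78 → 0 °C; i-Pr3SiOTf, −78 → 0 °C
Reagents that add atoms: dibromomethane, BrCBr; triisopropylsilyl trifluoromethanesulfonate, CC(C)[Si](OS(=O)(=O)C(F)(F)F)(C(C)C)C(C)C
Why: Kowalski ester homologation; addition of LiCHBr2, enolisation, bromine–lithium exchange and 1,2-shift of the alkenyl group give the ynolate with the (Z) geometry retained, and the bulky silyl triflate silylates it on oxygen.

**Step 4**
Reactants: 4 3-ethoxycyclobut-2-en-1-one; 9 triisopropyl{[(3Z)-5-methylhexa-3,5-dien-1-yn-1-yl]oxy}silane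
Product: 16 7-ethoxy-2,2-dimethyl-5-[(triisopropylsilyl)oxy]-2H-chromene, via 3-ethoxybuta-1,3-dien-1-one 10 (not isolated), via 4-(1-ethoxyethenyl)-2-[(1Z)-3-methylbuta-1,3-dien-1-yl]-3-[(triisopropylsilyl)oxy]cyclobut-2-en-1-one 11 (not isolated), via (3E)-5-ethoxy-2-[(1Z)-3-methylbuta-1,3-dien-1-yl]-3-[(triisopropylsilyl)oxy]hexa-1,3,5-trien-1-one 12 (not isolated), via 5-ethoxy-2-[(1Z)-3-methylbuta-1,3-dien-1-yl]-3-[(triisopropylsilyl)oxy]cyclohexa-2,4-dien-1-one 13 (not isolated), via 5-ethoxy-2-[(1Z)-3-methylbuta-1,3-dien-1-yl]-3-[(triisopropylsilyl)oxy]phenol 14 (not isolated), via (6Z)-3-ethoxy-6-(3-methylbut-2-en-1-ylidene)-5-[(triisopropylsilyl)oxy]cyclohexa-2,4-dien-1-one 15 (not isolated)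
Conditions: 4 (1.3 equiv), PhMe (0.3 M), 80 °C, then 110 °C, sealed tube, argon
Reagents that add atoms: none
Why: Proposed new method: on heating, 4 opens by conrotatory 4π cleavage to the vinylketene 10, whose carbonyl carbon is attacked by the nucleophilic alkyne carbon of 9 (the one carrying the dienyl group, polarised by the silyloxy oxygen), and the [2+2] adduct 11 reopens reversibly to the dienylketene 12. Ring B closes by 6π electrocyclisation of 12 (C8–C8a, after C4a–C8a and C5–C6 were made in the cycloaddition), and 13 tautomerises to the phenol 14. The pyran closes from 14 by a [1,7] hydrogen shift from the phenolic oxygen to the diene terminus, giving the ortho-quinone methide 15, followed by oxa-6π electrocyclisation (O1–C2) with return of the aromatic ring. The closest known reactions are the thermal benzannulation of cyclobutenones with silyl ynol ethers and the thermal cyclisation of (Z)-2-dienylphenols to 2,2-dimethylchromenes; new is their merger in one flask on a dienyl-substituted ynol ether. No stereocentre is formed. The step needs the regiochemistry of the [2+2] addition, which the polarity of the ynol ether secures by placing the dienyl carbon next to the ketene-derived oxygen and the silyloxy group at C5; it needs the (Z) double bond from step 2, without which the hydrogen shift cannot occur; and it needs the ketene to choose the donor-substituted triple bond over the diene. Because 14 is consumed within the molecule, it cannot protonate unreacted 9.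

**Step 5**
Reactants: 16 7-ethoxy-2,2-dimethyl-5-[(triisopropylsilyl)oxy]-2H-chromene
Product: 18 7-ethoxy-2,2-dimethyl-2H-chromen-5-yl 2-methylpropanoate, via 7-ethoxy-2,2-dimethyl-2H-chromen-5-ol 17 (not isolated)
Conditions: Bu4NF, THF, 0 °C; then (i-PrCO)2O, 4-(dimethylamino)pyridine (cat.), 0 °C → rt
Reagents that add atoms: 2-methylpropanoic anhydride, CC(C)C(=O)OC(=O)C(C)C
Why: Fluoride cleaves the aryl silyl ether, and the phenoxide of 17 is acylated in the same flask; it is the only nucleophilic site present.

**Step 6**
Reactants: 18 7-ethoxy-2,2-dimethyl-2H-chromen-5-yl 2-methylpropanoate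
Product: 19 1-(7-ethoxy-5-hydroxy-2,2-dimethyl-2H-chromen-6-yl)-2-methylpropan-1-one
Conditions: TiCl4, CH2Cl2, −20 °C → rt
Reagents that add atoms: none
Why: Fries rearrangement; the acyl group moves to the only free ortho position, C6 (C4a is substituted), where the product is held as a six-membered titanium chelate, and the low temperature is meant to spare the C3=C4 bond.

**Step 7**
Reactants: 19 1-(7-ethoxy-5-hydroxy-2,2-dimethyl-2H-chromen-6-yl)-2-methylpropan-1-one
Product: 20 1-(5,7-dihydroxy-2,2-dimethyl-2H-chromen-6-yl)-2-methylpropan-1-one
Conditions: BCl3, CH2Cl2, −78 → 0 °C; then aq. NaHCO3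
Reagents that add atoms: none
Why: Chelation-assisted ether cleavage; boron bound to the C6 carbonyl oxygen activates the neighbouring C7 ethoxy group and chloride removes the ethyl group by SN2, while O1, para to the ketone and not chelated, should stay intact at low temperature.

**Step 8**
Reactants: 21 2-methylbenzene-1,3,5-triol
Product: 22 2-methyl-1-(2,4,6-trihydroxy-3-methylphenyl)propan-1-one
Conditions: i-PrCOCl, AlCl3, PhNO2, rt → 60 °C; then ice-water
Reagents that add atoms: 2-methylpropanoyl chloride, CC(C)C(Cl)=O
Why: Friedel–Crafts acylation of a highly activated arene; the two free positions of 21 are equivalent, so a single ketone results, and the acyl group deactivates the ring against a second acylation.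

**Step 9**
Reactants: 22 2-methyl-1-(2,4,6-trihydroxy-3-methylphenyl)propan-1-one
Product: 23 (4R)-3,5-dihydroxy-4-methyl-4-(3-methylbut-2-en-1-yl)-2-(2-methylpropanoyl)cyclohexa-2,5-dien-1-one
Conditions: prenyl bromide (1.0 equiv), N-(9-anthracenylmethyl)-O-allylcinchonidinium or -cinchoninium bromide (20 mol %, the appropriate pseudoenantiomer for (R)-23), CsOH·H2O, 4 Å molecular sieves, CH2Cl2, −50 °C; then 1 M HCl
Reagents that add atoms: 1-bromo-3-methylbut-2-ene, CC(C)=CCBr
Why: Asymmetric phase-transfer alkylation with dearomatisation; the caesium phenolate pairs with the chiral ammonium ion, which covers one face of the methyl-bearing ring carbon (the most electron-rich carbon of the phenolate), and prenyl bromide attacks the open face by SN2 to set the quaternary centre. The product is a stabilised enolate and should resist a second alkylation.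

**Step 10**
Reactants: 20 1-(5,7-dihydroxy-2,2-dimethyl-2H-chromen-6-yl)-2-methylpropan-1-one
Product: 24 1-{8-[(dimethylamino)methyl]-5,7-dihydroxy-2,2-dimethyl-2H-chromen-6-yl}-2-methylpropan-1-one
Conditions: dimethylmethylideneammonium iodide, Et3N, CH2Cl2, 0 °C → rt
Reagents that add atoms: N,N-dimethylmethylideneammonium iodide, C=[N+](C)C.[I-]
Why: Mannich aminomethylation by the preformed iminium ion at C8, the only free position of ring B, ortho to the C7 hydroxyl.

**Step 11**
Reactants: 24 1-{8-[(dimethylamino)methyl]-5,7-dihydroxy-2,2-dimethyl-2H-chromen-6-yl}-2-methylpropan-1-one; 23 (4R)-3,5-dihydroxy-4-methyl-4-(3-methylbut-2-en-1-yl)-2-(2-methylpropanoyl)cyclohexa-2,5-dien-1-one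
Product: 25 (4R)-6-{[5,7-dihydroxy-2,2-dimethyl-6-(2-methylpropanoyl)-2H-chromen-8-yl]methyl}-3,5-dihydroxy-4-methyl-4-(3-methylbut-2-en-1-yl)-2-(2-methylpropanoyl)cyclohexa-2,5-dien-1-one
Conditions: 23 (1.2 equiv), 1,4-dioxane, 90 °C; then pH 4 buffer wash
Reagents that add atoms: none
Why: Thermal loss of dimethylamine from the phenolic Mannich base gives an ortho-quinone methide (C7=O, C8=CH2), to which the free enol carbon of 23 adds in a Michael reaction that restores the aromatic ring; the quaternary stereocentre takes no part.

## Compound list

1 | acetone (propan-2-one) | CC(C)=O | starting material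
2 | ethoxyacetylene (ethoxyethyne) | CCOC#C | starting material
3 | ketene (ethenone) | C=C=O | intermediate
4 | 3-ethoxycyclobut-2-en-1-one | CCOC1=CC(=O)C1 | intermediate
5 | methacrolein (2-methylprop-2-enal) | CC(=C)C=O | starting material
6 | methyl (2Z)-4-methylpenta-2,4-dienoate | COC(=O)/C=C\C(C)=C | intermediate
7 | lithium (3Z)-1,1-dibromo-5-methylhexa-1,3,5-trien-2-olate | [Li+].[O-]C(=C(Br)Br)/C=C\C(C)=C | intermediate
8 | lithium (3Z)-5-methylhexa-3,5-dien-1-yn-1-olate | [Li+].[O-]C#C/C=C\C(C)=C | intermediate
9 | triisopropyl{[(3Z)-5-methylhexa-3,5-dien-1-yn-1-yl]oxy}silane | CC(=C)/C=C\C#CO[Si](C(C)C)(C(C)C)C(C)C | intermediate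
10 | 3-ethoxybuta-1,3-dien-1-one | CCOC(=C)C=C=O | intermediate
11 | 4-(1-ethoxyethenyl)-2-[(1Z)-3-methylbuta-1,3-dien-1-yl]-3-[(triisopropylsilyl)oxy]cyclobut-2-en-1-one (racemic at C4) | CCOC(=C)C1C(=O)C(/C=C\C(C)=C)=C1O[Si](C(C)C)(C(C)C)C(C)C | intermediate
12 | (3E)-5-ethoxy-2-[(1Z)-3-methylbuta-1,3-dien-1-yl]-3-[(triisopropylsilyl)oxy]hexa-1,3,5-trien-1-one | O=C=C(/C=C\C(C)=C)/C(O[Si](C(C)C)(C(C)C)C(C)C)=C\C(OCC)=C | intermediate
13 | 5-ethoxy-2-[(1Z)-3-methylbuta-1,3-dien-1-yl]-3-[(triisopropylsilyl)oxy]cyclohexa-2,4-dien-1-one | O=C1CC(OCC)=CC(O[Si](C(C)C)(C(C)C)C(C)C)=C1/C=C\C(C)=C | intermediate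
14 | 5-ethoxy-2-[(1Z)-3-methylbuta-1,3-dien-1-yl]-3-[(triisopropylsilyl)oxy]phenol | CCOc1cc(O)c(/C=C\C(C)=C)c(O[Si](C(C)C)(C(C)C)C(C)C)c1 | intermediate
15 | (6Z)-3-ethoxy-6-(3-methylbut-2-en-1-ylidene)-5-[(triisopropylsilyl)oxy]cyclohexa-2,4-dien-1-one | CCOC1=CC(=O)/C(=C\C=C(C)C)C(O[Si](C(C)C)(C(C)C)C(C)C)=C1 | intermediate
16 | 7-ethoxy-2,2-dimethyl-5-[(triisopropylsilyl)oxy]-2H-chromene | CCOc1cc(O[Si](C(C)C)(C(C)C)C(C)C)c2C=CC(C)(C)Oc2c1 | intermediate
17 | 7-ethoxy-2,2-dimethyl-2H-chromen-5-ol | CCOc1cc(O)c2C=CC(C)(C)Oc2c1 | intermediate
18 | 7-ethoxy-2,2-dimethyl-2H-chromen-5-yl 2-methylpropanoate | CCOc1cc(OC(=O)C(C)C)c2C=CC(C)(C)Oc2c1 | intermediate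
19 | 1-(7-ethoxy-5-hydroxy-2,2-dimethyl-2H-chromen-6-yl)-2-methylpropan-1-one | CCOc1cc2OC(C)(C)C=Cc2c(O)c1C(=O)C(C)C | intermediate
20 | 1-(5,7-dihydroxy-2,2-dimethyl-2H-chromen-6-yl)-2-methylpropan-1-one | CC(C)C(=O)c1c(O)cc2OC(C)(C)C=Cc2c1O | intermediate
21 | 2-methylbenzene-1,3,5-triol | Cc1c(O)cc(O)cc1O | starting material
22 | 2-methyl-1-(2,4,6-trihydroxy-3-methylphenyl)propan-1-one | CC(C)C(=O)c1c(O)cc(O)c(C)c1O | intermediate
23 | (4R)-3,5-dihydroxy-4-methyl-4-(3-methylbut-2-en-1-yl)-2-(2-methylpropanoyl)cyclohexa-2,5-dien-1-one | CC(C)=CC[C@]1(C)C(O)=CC(=O)C(C(=O)C(C)C)=C1O | intermediate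
24 | 1-{8-[(dimethylamino)methyl]-5,7-dihydroxy-2,2-dimethyl-2H-chromen-6-yl}-2-methylpropan-1-one | CC(C)C(=O)c1c(O)c(CN(C)C)c2OC(C)(C)C=Cc2c1O | intermediate
25 | (4R)-6-{[5,7-dihydroxy-2,2-dimethyl-6-(2-methylpropanoyl)-2H-chromen-8-yl]methyl}-3,5-dihydroxy-4-methyl-4-(3-methylbut-2-en-1-yl)-2-(2-methylpropanoyl)cyclohexa-2,5-dien-1-one | CC(C)=CC[C@]1(C)C(O)=C(Cc2c(O)c(C(=O)C(C)C)c(O)c3c2OC(C)(C)C=C3)C(=O)C(C(=O)C(C)C)=C1O | target

## Step count and least certain steps

Total: 11 steps. Longest linear sequence: 8 steps (2, 3, 4, 5, 6, 7, 10, 11, from methacrolein 5). The ring A branch has 2 steps (8, 9) before the union.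

**Step 4 (key step).** The most likely failure is that the donor-substituted cyclobutenone opens too slowly at temperatures the ynol ether tolerates, so that 9 is lost by silyl shift to a silylketene or by polymerisation of the dienyne. The second risk is that the vinylketene adds to the diene instead of the triple bond. Fallback by known chemistry, setting out from 4 and returning at 16: ethyl 4-methylpent-3-enoate F1 is taken through the same homologation and O-silylation to triisopropyl[(5-methylhex-4-en-1-yn-1-yl)oxy]silane F2. Benzannulation of F2 with 4 in PhMe at 80–110 °C, a reaction of the established kind with no diene present, stops at 5-ethoxy-2-(3-methylbut-2-en-1-yl)-3-[(triisopropylsilyl)oxy]phenol F3. Dehydrogenative cyclisation of this ortho-prenylphenol with 2,3-dichloro-5,6-dicyano-1,4-benzoquinone in benzene then closes the pyran through the same ortho-quinone methide 15 and gives 16.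

**Step 9.** Facial discrimination may be poor, because the two flanks of the prochiral carbon differ only in remote substitution. Alkylation may also go to the unsubstituted ring carbon (which rearomatises) or to oxygen. Fallback from 22 back to 23: prenyl bromide with NaOMe in MeOH at 0 °C gives the racemic acid, rac-3,5-dihydroxy-4-methyl-4-(3-methylbut-2-en-1-yl)-2-(2-methylpropanoyl)cyclohexa-2,5-dien-1-one F4, freed from its aromatic isomer by chromatography. The racemate is resolved by fractional crystallisation of the 1-phenylethanaminium salt of the R acid F5 (with the amine as a single enantiomer, whichever gives the crystalline salt of the R acid), and dilute HCl returns 23.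

**Step 6.** TiCl4 and the HCl formed may protonate or add to the C3=C4 bond of the chromene, and part of the acyl group may migrate to C8. Fallback from 16 back to 19: Bu4NF gives 17, now isolated. MgCl2, Et3N and paraformaldehyde in MeCN formylate only ortho to the free hydroxyl and give 7-ethoxy-5-hydroxy-2,2-dimethyl-2H-chromene-6-carbaldehyde F6. i-PrMgCl in THF gives 1-(7-ethoxy-5-hydroxy-2,2-dimethyl-2H-chromen-6-yl)-2-methylpropan-1-ol F7, and MnO2 in CH2Cl2 oxidises it to 19; no step of this sequence is acidic.

**Step 7.** The Lewis acid may open the pyran at O1–C2 (tertiary allylic ionisation) or add HCl to C3=C4, and the ethyl ether may cleave more slowly than a methyl ether would. Fallback from 19 to 20 under basic conditions: NaSEt in DMF at 120–130 °C removes the ethyl group by SN2 at carbon; no new compound is involved.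

**Step 3.** LiCHBr2 or n-BuLi may add in conjugate fashion to the dienoate, and the volatile, polymerisable ester 6 may be lost. Fallback from 5, returning at 9 through 8: olefination of 5 with (iodomethyl)triphenylphosphonium iodide and NaN(SiMe3)2 (Stork–Zhao) gives (1Z)-1-iodo-3-methylbuta-1,3-diene F8. Sonogashira coupling with ethynyltrimethylsilane (Pd(PPh3)4, CuI, Et3N) gives trimethyl[(3Z)-5-methylhexa-3,5-dien-1-yn-1-yl]silane F9, and K2CO3 in MeOH gives (3Z)-5-methylhexa-3,5-dien-1-yne F10. Its lithium acetylide (n-BuLi) is oxidised with LiOOt-Bu to the ynolate 8, which is silylated with i-Pr3SiOTf to 9.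

**Step 11.** Retro-Michael exchange of the methylene bridge at 90 °C may scramble the halves into symmetrical dimers, and the ortho-quinone methide may self-condense. Fallback with reversed polarity, from 23 and 20 to 25: 23 and dimethylmethylideneammonium iodide give (4R)-6-[(dimethylamino)methyl]-3,5-dihydroxy-4-methyl-4-(3-methylbut-2-en-1-yl)-2-(2-methylpropanoyl)cyclohexa-2,5-dien-1-one F11. Warming F11 with 20 releases the 2-methylene trione, which C8 of 20 attacks as the nucleophile.

## Further compounds

F1 | step 4 | ethyl 4-methylpent-3-enoate | CCOC(=O)CC=C(C)C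
F2 | step 4 | triisopropyl[(5-methylhex-4-en-1-yn-1-yl)oxy]silane | CC(C)=CCC#CO[Si](C(C)C)(C(C)C)C(C)C
F3 | step 4 | 5-ethoxy-2-(3-methylbut-2-en-1-yl)-3-[(triisopropylsilyl)oxy]phenol | CCOc1cc(O)c(CC=C(C)C)c(O[Si](C(C)C)(C(C)C)C(C)C)c1
F4 | step 9 | rac-3,5-dihydroxy-4-methyl-4-(3-methylbut-2-en-1-yl)-2-(2-methylpropanoyl)cyclohexa-2,5-dien-1-one | CC(C)=CCC1(C)C(O)=CC(=O)C(C(=O)C(C)C)=C1O
F5 | step 9 | 1-phenylethanaminium salt of the R acid 23 (the amine, one enantiomer, is written without its stereodescriptor) | CC(C)=CC[C@]1(C)C(O)=CC(=O)C(C(=O)C(C)C)=C1[O-].CC([NH3+])c1ccccc1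
F6 | step 6 | 7-ethoxy-5-hydroxy-2,2-dimethyl-2H-chromene-6-carbaldehyde | CCOc1cc2OC(C)(C)C=Cc2c(O)c1C=O
F7 | step 6 | 1-(7-ethoxy-5-hydroxy-2,2-dimethyl-2H-chromen-6-yl)-2-methylpropan-1-ol (racemic) | CCOc1cc2OC(C)(C)C=Cc2c(O)c1C(O)C(C)C
F0 | step 7 | none | none
F8 | step 3 | (1Z)-1-iodo-3-methylbuta-1,3-diene | CC(=C)/C=C\I
F9 | step 3 | trimethyl[(3Z)-5-methylhexa-3,5-dien-1-yn-1-yl]silane | CC(=C)/C=C\C#C[Si](C)(C)C
F10 | step 3 | (3Z)-5-methylhexa-3,5-dien-1-yne | CC(=C)/C=C\C#C
F11 | step 11 | (4R)-6-[(dimethylamino)methyl]-3,5-dihydroxy-4-methyl-4-(3-methylbut-2-en-1-yl)-2-(2-methylpropanoyl)cyclohexa-2,5-dien-1-one | CC(C)=CC[C@]1(C)C(O)=C(CN(C)C)C(=O)C(C(=O)C(C)C)=C1O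
A1 | alternative 1 | (3R)-3-methyl-3-(3-methylbut-2-en-1-yl)-6-(3-methyl-2-oxobutyl)-2H-pyran-2,4(3H)-dione | CC(C)=CC[C@]1(C)C(=O)C=C(CC(=O)C(C)C)OC1=O
A2 | alternative 1 | (4R)-3,5-dihydroxy-4-methyl-4-(3-methylbut-2-en-1-yl)-2-(2-methylpropanoyl)cyclohexa-2,5-dien-1-one (identical with 23) | CC(C)=CC[C@]1(C)C(O)=CC(=O)C(C(=O)C(C)C)=C1O
A3 | alternative 2 | methyl (2S)-7-[5,7-bis(methoxymethoxy)-2,2-dimethyl-6-(2-methylpropanoyl)-2H-chromen-8-yl]-2-methyl-2-(3-methylbut-2-en-1-yl)-4-(2-methylpropanoyl)-3,5-dioxoheptanoate | COC(=O)[C@@](C)(CC=C(C)C)C(=O)C(C(=O)C(C)C)C(=O)CCc1c(OCOC)c(C(=O)C(C)C)c(OCOC)c2C=CC(C)(C)Oc12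
A4 | alternative 2 | bis(methoxymethyl) ether of 25 at the C5 and C7 hydroxyls of ring B | CC(C)=CC[C@]1(C)C(O)=C(Cc2c(OCOC)c(C(=O)C(C)C)c(OCOC)c3c2OC(C)(C)C=C3)C(=O)C(C(=O)C(C)C)=C1O
A5 | alternative 3 | 3,5-bis(methoxymethoxy)-2-(trimethylsilyl)phenyl trifluoromethanesulfonate | COCOc1cc(OCOC)c([Si](C)(C)C)c(OS(=O)(=O)C(F)(F)F)c1
A6 | alternative 3 | 3-methylbut-2-enal | CC(C)=CC=O
A7 | alternative 3 | 5,7-bis(methoxymethoxy)-2,2-dimethyl-2H-chromene | COCOc1cc(OCOC)c2C=CC(C)(C)Oc2c1
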